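**Plan**

- Retrosynthesis: the allyl group is cut at its CH2–vinyl bond and the ring A phenol is masked as a silyl ether, which leads back to a ring B benzaldehyde. The C8–O bond to ring B is cut next, then the C7–ring A bond, leaving a three-carbon unit derived from lactate.
- Enabling feature: the C8 oxygen sits on the ring B carbon flanked by two methoxy groups and para to the allyl carbon. With that para carbon held as a formyl group, the flanked carbon becomes an electron-poor C–Br position that the C8 alcohol can etherify under palladium catalysis without any bond to C8 being broken.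
- Forward order: ethyl (S)-lactate → (S)-2-(benzyloxy)propanal; ring A Grignard addition (C7–aryl bond); O-methylation at C7; debenzylation; aryl ether coupling with 4-bromo-3,5-dimethoxybenzaldehyde; CHO → CH2OH → CH2Br → allyl; desilylation. No ring is built; both arenes are bought.
- Stereochemistry: C8 (S) comes from ethyl (S)-lactate and its C–O bond is never broken. C7 (S) is set by chelation-controlled Grignard addition, syn to the C8 oxygen (threo).

Key step: step 7

Remark: C7 is the benzylic carbon bearing OMe and C8 the methyl-bearing carbon; ring A is the 4-hydroxy-3-methoxyphenyl ring and ring B the allyl-dimethoxyphenyl ring; reagents named without a number are taken as commercially available.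

**Route**

Step 1
Reactants: 1 ethyl (S)-lactate
Product: 2 ethyl (S)-2-(benzyloxy)propanoate
Conditions: BnOC(=NH)CCl3, TfOH (cat.), cyclohexane/CH2Cl2, rt
Reagents that add atoms: benzyl 2,2,2-trichloroacetimidate, N=C(OCc1ccccc1)C(Cl)(Cl)Cl
Why: Acid-catalysed O-benzylation with a trichloroacetimidate alkylates the hydroxyl without base, so the stereocentre next to the ester (the future C8) should not epimerise.

Step 2
Reactants: 2 ethyl (S)-2-(benzyloxy)propanoate
Product: 3 (S)-2-(benzyloxy)propanal
Conditions: i-Bu2AlH, CH2Cl2, −78 °C; then MeOH, aq. potassium sodium tartrate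
Reagents that add atoms: none
Why: Partial ester reduction with i-Bu2AlH at low temperature should stop at the aluminium hemiacetal, which releases the aldehyde only on work-up; the aldehyde is used at once to avoid α-epimerisation.

Step 3
Reactants: 4 4-bromo-2-methoxyphenol
Product: 5 (4-bromo-2-methoxyphenoxy)triisopropylsilane
Conditions: TIPSCl, imidazole, DMF, rt
Reagents that add atoms: triisopropylsilyl chloride, CC(C)[Si](Cl)(C(C)C)C(C)C
Why: Imidazole-promoted silylation of a phenol masks the acidic OH for the organomagnesium step with a bulky group that should survive base, hydride, hydrogenation and the coupling.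

Step 4
Reactants: 5 (4-bromo-2-methoxyphenoxy)triisopropylsilane; 3 (S)-2-(benzyloxy)propanal
Product: 7 (1S,2S)-2-(benzyloxy)-1-[3-methoxy-4-(triisopropylsilyloxy)phenyl]propan-1-ol, via aryl Grignard reagent 6 (not isolated)
Conditions: Mg, THF, 40 °C; then 3 precomplexed with MgBr2·OEt2, CH2Cl2, −78 °C; then H2O
Reagents that add atoms: none
Why: Chelation-controlled Grignard addition: magnesium bridges the carbonyl and benzyloxy oxygens into a five-membered chelate and the aryl group attacks the face opposite the methyl group, which should set C7 as S, syn to the C8 oxygen.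

Step 5
Reactants: 7 (1S,2S)-2-(benzyloxy)-1-[3-methoxy-4-(triisopropylsilyloxy)phenyl]propan-1-ol
Product: 8 {4-[(1S,2S)-2-(benzyloxy)-1-methoxypropyl]-2-methoxyphenoxy}triisopropylsilane
Conditions: NaH, MeI, THF, 0 °C → rt
Reagents that add atoms: iodomethane, CI
Why: Williamson etherification of the sodium alkoxide with iodomethane forms the C7 methyl ether on oxygen, so no bond at either stereocentre is touched.

Step 6
Reactants: 8 {4-[(1S,2S)-2-(benzyloxy)-1-methoxypropyl]-2-methoxyphenoxy}triisopropylsilane
Product: 9 (1S,2S)-1-methoxy-1-[3-methoxy-4-(triisopropylsilyloxy)phenyl]propan-2-ol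
Conditions: H2 (1 atm), 10% Pd/C, EtOAc, rt
Reagents that add atoms: none
Why: Catalytic hydrogenolysis of the primary benzyl ether in neutral ethyl acetate should free the C8 hydroxyl, since the secondary, electron-rich benzylic methyl ether at C7 is cleaved far more slowly and the aryl silyl ether is inert.

Step 7
Reactants: 9 (1S,2S)-1-methoxy-1-[3-methoxy-4-(triisopropylsilyloxy)phenyl]propan-2-ol; 10 4-bromo-3,5-dimethoxybenzaldehyde
Product: 11 3,5-dimethoxy-4-{[(1S,2S)-1-methoxy-1-(3-methoxy-4-triisopropylsilyloxyphenyl)propan-2-yl]oxy}benzaldehyde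
Conditions: Pd2(dba)3 (cat.), 2-(di-tert-butylphosphino)-3-methoxy-6-methyl-2',4',6'-triisopropylbiphenyl (cat.), Cs2CO3, toluene, 90 °C
Reagents that add atoms: none
Why: Zerovalent palladium carrying the bulky di-tert-butyl biaryl phosphine inserts into the C–Br bond of 10, helped by the para formyl group; the caesium alkoxide of 9 then replaces bromide on divalent palladium and C–O reductive elimination releases aryl ether 11. The closest known reaction type is the palladium-catalysed etherification of secondary alcohols with aryl bromides under bulky biaryl phosphine ligation (Buchwald–Hartwig-type C–O coupling). No ring closes and no stereocentre is created: the C8–O bond of 9 is never broken, so C8 stays S and the 7S,8S (threo) pair passes through unchanged. The selectivity needed is reductive elimination ahead of β-hydride elimination from the palladium alkoxide, which would give a ketone and the debrominated arene; the ligand bulk, the two ortho methoxy groups and the electron-poor formyl-bearing aryl group should all speed reductive elimination. The weak, poorly soluble base Cs2CO3 in toluene keeps the alkoxide concentration low, which should spare the non-enolisable aldehyde and the bulky aryl silyl ether, and holding the future allyl carbon as CHO keeps an isomerisable alkene away from palladium hydrides.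

Step 8
Reactants: 11 3,5-dimethoxy-4-{[(1S,2S)-1-methoxy-1-(3-methoxy-4-triisopropylsilyloxyphenyl)propan-2-yl]oxy}benzaldehyde
Product: 12 (3,5-dimethoxy-4-{[(1S,2S)-1-methoxy-1-(3-methoxy-4-triisopropylsilyloxyphenyl)propan-2-yl]oxy}phenyl)methanol
Conditions: NaBH4, MeOH/THF, 0 °C
Reagents that add atoms: none
Why: Borohydride reduction of an aryl aldehyde to the benzylic alcohol is chemoselective and leaves the ethers and the silyl ether alone.

Step 9
Reactants: 12 (3,5-dimethoxy-4-{[(1S,2S)-1-methoxy-1-(3-methoxy-4-triisopropylsilyloxyphenyl)propan-2-yl]oxy}phenyl)methanol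
Product: 13 {4-[(1S,2S)-2-[4-(bromomethyl)-2,6-dimethoxyphenoxy]-1-methoxypropyl]-2-methoxyphenoxy}triisopropylsilane
Conditions: CBr4, PPh3, CH2Cl2, 0 °C
Reagents that add atoms: carbon tetrabromide, BrC(Br)(Br)Br
Why: The Appel reaction converts the primary benzylic alcohol into the bromide through an alkoxyphosphonium ion under neutral conditions, so the acid-sensitive C7 benzylic ether should be spared.

Step 10
Reactants: 13 {4-[(1S,2S)-2-[4-(bromomethyl)-2,6-dimethoxyphenoxy]-1-methoxypropyl]-2-methoxyphenoxy}triisopropylsilane
Product: 14 {4-[(1S,2S)-2-(4-allyl-2,6-dimethoxyphenoxy)-1-methoxypropyl]-2-methoxyphenoxy}triisopropylsilane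
Conditions: CH2=CHMgBr, CuI (cat.), 2,2'-bipyridyl (cat.), THF, −20 → 0 °C
Reagents that add atoms: vinylmagnesium bromide, C=C[Mg]Br
Why: Copper-catalysed cross-coupling of a benzylic bromide with a vinyl Grignard reagent replaces bromide by vinyl and should give the allyl arene directly, with the terminal alkene formed out of conjugation.

Step 11
Reactants: 14 {4-[(1S,2S)-2-(4-allyl-2,6-dimethoxyphenoxy)-1-methoxypropyl]-2-methoxyphenoxy}triisopropylsilane
Product: 15 4-[(1S,2S)-2-(4-allyl-2,6-dimethoxyphenoxy)-1-methoxypropyl]-2-methoxyphenol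
Conditions: Bu4NF, THF, 0 °C; then H2O
Reagents that add atoms: none
Why: Fluoride-mediated desilylation of the aryl silyl ether, driven by the strong Si–F bond, should release the phenol at 0 °C without moving the terminal alkene or touching the alkyl and aryl ethers.

**Compound list**

1 | ethyl (S)-lactate | C[C@H](O)C(=O)OCC | starting material
2 | ethyl (S)-2-(benzyloxy)propanoate | C[C@H](OCc1ccccc1)C(=O)OCC | intermediate
3 | (S)-2-(benzyloxy)propanal | C[C@H](OCc1ccccc1)C=O | intermediate
4 | 4-bromo-2-methoxyphenol | COc1cc(Br)ccc1O | starting material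
5 | (4-bromo-2-methoxyphenoxy)triisopropylsilane | COc1cc(Br)ccc1O[Si](C(C)C)(C(C)C)C(C)C | intermediate
6 | [3-methoxy-4-(triisopropylsilyloxy)phenyl]magnesium bromide (aryl Grignard reagent) | COc1cc([Mg]Br)ccc1O[Si](C(C)C)(C(C)C)C(C)C | intermediate
7 | (1S,2S)-2-(benzyloxy)-1-[3-methoxy-4-(triisopropylsilyloxy)phenyl]propan-1-ol | C[C@H](OCc1ccccc1)[C@@H](O)c1ccc(O[Si](C(C)C)(C(C)C)C(C)C)c(OC)c1 | intermediate
8 | {4-[(1S,2S)-2-(benzyloxy)-1-methoxypropyl]-2-methoxyphenoxy}triisopropylsilane | C[C@H](OCc1ccccc1)[C@@H](OC)c1ccc(O[Si](C(C)C)(C(C)C)C(C)C)c(OC)c1 | intermediate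
9 | (1S,2S)-1-methoxy-1-[3-methoxy-4-(triisopropylsilyloxy)phenyl]propan-2-ol | O[C@@H](C)[C@@H](OC)c1ccc(O[Si](C(C)C)(C(C)C)C(C)C)c(OC)c1 | intermediate
10 | 4-bromo-3,5-dimethoxybenzaldehyde | COc1cc(C=O)cc(OC)c1Br | starting material
11 | 3,5-dimethoxy-4-{[(1S,2S)-1-methoxy-1-(3-methoxy-4-triisopropylsilyloxyphenyl)propan-2-yl]oxy}benzaldehyde | O=Cc1cc(OC)c(O[C@@H](C)[C@@H](OC)c2ccc(O[Si](C(C)C)(C(C)C)C(C)C)c(OC)c2)c(OC)c1 | intermediate
12 | (3,5-dimethoxy-4-{[(1S,2S)-1-methoxy-1-(3-methoxy-4-triisopropylsilyloxyphenyl)propan-2-yl]oxy}phenyl)methanol | OCc1cc(OC)c(O[C@@H](C)[C@@H](OC)c2ccc(O[Si](C(C)C)(C(C)C)C(C)C)c(OC)c2)c(OC)c1 | intermediate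
13 | {4-[(1S,2S)-2-[4-(bromomethyl)-2,6-dimethoxyphenoxy]-1-methoxypropyl]-2-methoxyphenoxy}triisopropylsilane | BrCc1cc(OC)c(O[C@@H](C)[C@@H](OC)c2ccc(O[Si](C(C)C)(C(C)C)C(C)C)c(OC)c2)c(OC)c1 | intermediate
14 | {4-[(1S,2S)-2-(4-allyl-2,6-dimethoxyphenoxy)-1-methoxypropyl]-2-methoxyphenoxy}triisopropylsilane | C=CCc1cc(OC)c(O[C@@H](C)[C@@H](OC)c2ccc(O[Si](C(C)C)(C(C)C)C(C)C)c(OC)c2)c(OC)c1 | intermediate
15 | 4-[(1S,2S)-2-(4-allyl-2,6-dimethoxyphenoxy)-1-methoxypropyl]-2-methoxyphenol | C=CCc1cc(OC)c(O[C@@H](C)[C@@H](OC)c2ccc(O)c(OC)c2)c(OC)c1 | target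

**Step count and risks**

Total step count: 11. Longest linear sequence: 10 steps from ethyl (S)-lactate (steps 1, 2 and 4–11); step 3 lies in the ring A side branch.

Steps most likely to fail:

1. Step 7. The doubly ortho-substituted bromide may add to palladium or take up the alkoxide too slowly. β-Hydride elimination from the palladium alkoxide and hydride transfer to the formyl group would then consume the alcohol by oxidation and the bromide by reduction. Fallback: form the C8–O–aryl bond by a Mitsunobu reaction before C7 exists. Ethyl (R)-lactate (C[C@@H](O)C(=O)OCC) and commercially available 4-allyl-2,6-dimethoxyphenol (C=CCc1cc(OC)c(O)c(OC)c1) with PPh3 and DIAD in THF should give, with inversion, ethyl (S)-2-(4-allyl-2,6-dimethoxyphenoxy)propanoate F1. Reduction with i-Bu2AlH at −78 °C should give (S)-2-(4-allyl-2,6-dimethoxyphenoxy)propanal F2. Chelation-controlled addition of Grignard reagent 6 should give (1S,2S)-2-(4-allyl-2,6-dimethoxyphenoxy)-1-[3-methoxy-4-(triisopropylsilyloxy)phenyl]propan-1-ol F3, and NaH/MeI methylation of the C7 hydroxyl leads to 14. This fallback sets out from 5 (as its Grignard reagent 6) and comes back to the route at 14.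

2. Step 4. Facial selectivity may be poor if the non-chelated pathway competes because THF solvates magnesium, and aldehyde 3 may partly epimerise at its α-carbon; the former would erode the threo relationship. Fallback: replace substrate control by reagent control. The C7-epimeric mixture of 7 is oxidised with Dess–Martin periodinane (NaHCO3, CH2Cl2) to (S)-2-(benzyloxy)-1-[3-methoxy-4-(triisopropylsilyloxy)phenyl]propan-1-one F4. Corey–Bakshi–Shibata reduction with (S)-1-methyl-3,3-diphenyltetrahydro-1H,3H-pyrrolo[1,2-c][1,3,2]oxazaborole and BH3·SMe2 in THF should then deliver hydride to the face that gives the 1S carbinol, the aryl group acting as the large substituent. This fallback sets out from 7 (as the epimer mixture) and comes back at 7.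

3. Step 10. Wurtz-type homocoupling of the electron-rich benzylic bromide and its reduction by halogen–magnesium exchange may outrun the copper-mediated cross-coupling. Fallback: a Stille coupling under neutral conditions, with Bu3SnCH=CH2 and Pd(PPh3)4 (cat.) in toluene at 80 °C. Zerovalent palladium inserts into the benzylic C–Br bond and the vinyl group is transferred from tin, with no basic or strongly nucleophilic organometallic present. This fallback sets out from 13 and comes back at 14 without a new intermediate.

**Further compounds**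

F1 | step 7 | ethyl (S)-2-(4-allyl-2,6-dimethoxyphenoxy)propanoate | C[C@H](Oc1c(OC)cc(CC=C)cc1OC)C(=O)OCC
F2 | step 7 | (S)-2-(4-allyl-2,6-dimethoxyphenoxy)propanal | C[C@H](Oc1c(OC)cc(CC=C)cc1OC)C=O
F3 | step 7 | (1S,2S)-2-(4-allyl-2,6-dimethoxyphenoxy)-1-[3-methoxy-4-(triisopropylsilyloxy)phenyl]propan-1-ol | C[C@H](Oc1c(OC)cc(CC=C)cc1OC)[C@@H](O)c1ccc(O[Si](C(C)C)(C(C)C)C(C)C)c(OC)c1
F4 | step 4 | (S)-2-(benzyloxy)-1-[3-methoxy-4-(triisopropylsilyloxy)phenyl]propan-1-one | C[C@H](OCc1ccccc1)C(=O)c1ccc(O[Si](C(C)C)(C(C)C)C(C)C)c(OC)c1
F0 | step 10 | none | none
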